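**Retrosynthetic overview**

1. The C5=C1'' bond is cut by a Knoevenagel disconnection into the (7S) acetate half 25 (C5 methylene) and the (6R,7R) enal half 26; the four aryl silyl ethers come off last.
2. Both halves derive from one racemic 7-hydroxy-7-methyl-1H-isochromene-6,8-dione 17. Because the two C7 centres are of opposite sense, a ketoreductase resolution sends both enantiomers forward: the unreduced 7S ketone to 25, the 6R,7R diol to 26.
3. 17 comes from late hydroxylative dearomatisation of the resorcinol 15, so each carbocycle is bought as an arene (first ring) and carried aromatic through the ring closure.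
4. The pyran ring (second ring) is closed at C4–C4a by an intramolecular 6-endo Heck reaction of the C4a bromide onto a 2-alkoxy-1,3-diene made from an ester by methylenation.
5. Enabling feature: C3 of the pyran ring carries both the ring oxygen O2 and the (E)-propenyl chain, so C4=C3–C1'=C2' is a 2-oxy-1,3-diene with C4 as its free terminus, and the ring-fusion carbon C4a can hold bromide at the arene oxidation level.

Key step: step 9

Remark: the SMILES is read as 7S in the acetoxypropenyl half and 6R,7R in the other half (with the pyran rings drawn alike the two C7 centres are of opposite sense); isochromene numbering is used (C1H2, O2, C3, C4, C4a, C5 to C8, C8a; side chain C1' to C3'; linker C1'' to C3''), and 16 and 17 are drawn as the 6,8-diketo tautomers.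

**Route**

Step 1
Reactants: 1 2,6-dimethoxytoluene
Product: 3 5-bromo-1,3-dimethoxy-2-methylbenzene, via aryl pinacol boronate 2 (not isolated)
Conditions: [Ir(OMe)(cod)]2 (cat.), 4,4'-di-tert-butyl-2,2'-bipyridine, B2pin2, THF, 80 °C; then CuBr2, MeOH/H2O, 80 °C
Reagents that add atoms: bis(pinacolato)diboron, CC1(C)OB(OC1(C)C)B1OC(C)(C)C(C)(C)O1 (boron of 2); copper dibromide, Br[Cu]Br (bromine of 3)
Why: Iridium-catalysed C–H borylation is sterically controlled and should occur only at the one ring position not flanked by a substituent, and copper-mediated bromodeboronation then places bromine meta to both methoxy groups, where electrophilic bromination cannot reach.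

Step 2
Reactants: 3 5-bromo-1,3-dimethoxy-2-methylbenzene
Product: 5 6-bromo-2,4-dimethoxy-3-methylbenzaldehyde, via aryl iminium chloride 4 (not isolated)
Conditions: POCl3, DMF, 0 to 80 °C; then aq. NaOAc
Reagents that add atoms: N,N-dimethylformamide, CN(C)C=O (formyl carbon); water, O (aldehyde oxygen)
Why: Vilsmeier–Haack formylation should go to the only free ring positions, which are equivalent and lie ortho and para to the two methoxy groups.

Step 3
Reactants: 5 6-bromo-2,4-dimethoxy-3-methylbenzaldehyde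
Product: 6 6-bromo-2,4-dihydroxy-3-methylbenzaldehyde
Conditions: BBr3, CH2Cl2, –78 °C to rt; then H2O
Reagents that add atoms: none
Why: Boron tribromide cleaves both aryl methyl ethers (Lewis acid ether cleavage) and leaves the aldehyde and the aryl bromide untouched.

Step 4
Reactants: 6 6-bromo-2,4-dihydroxy-3-methylbenzaldehyde
Product: 7 6-bromo-3-methyl-2,4-bis(triisopropylsilyloxy)benzaldehyde
Conditions: i-Pr3SiOTf, 2,6-lutidine, CH2Cl2, 0 °C to rt
Reagents that add atoms: triisopropylsilyl trifluoromethanesulfonate, CC(C)[Si](OS(=O)(=O)C(F)(F)F)(C(C)C)C(C)C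
Why: A silyl triflate with a hindered pyridine base silylates both phenols, including the hydrogen-bonded one, and the bulky silyl groups are chosen because they resist migration to the benzylic oxygen and survive steps 5 to 9.

Step 5
Reactants: 7 6-bromo-3-methyl-2,4-bis(triisopropylsilyloxy)benzaldehyde
Product: 8 [6-bromo-3-methyl-2,4-bis(triisopropylsilyloxy)phenyl]methanol
Conditions: i-Bu2AlH, CH2Cl2, –78 °C; then aq. potassium sodium tartrate (KNaC4H4O6)
Reagents that add atoms: none
Why: Low-temperature hydride reduction of the aldehyde with a neutral aluminium hydride gives the benzylic alcohol without touching the aryl bromide and without a free basic alkoxide that could trigger silyl migration.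

Step 6
Reactants: 8 [6-bromo-3-methyl-2,4-bis(triisopropylsilyloxy)phenyl]methanol; 9 (diethoxyphosphoryl)acetic acid
Product: 10 [6-bromo-3-methyl-2,4-bis(triisopropylsilyloxy)phenyl]methyl (diethoxyphosphoryl)acetate
Conditions: N,N'-dicyclohexylcarbodiimide, 4-dimethylaminopyridine (cat.), CH2Cl2, 0 °C to rt
Reagents that add atoms: none
Why: Steglich esterification of a primary benzylic alcohol is reliable and installs the phosphonate for the next step.

Step 7
Reactants: 10 [6-bromo-3-methyl-2,4-bis(triisopropylsilyloxy)phenyl]methyl (diethoxyphosphoryl)acetate; 11 (tert-butyldimethylsilyloxy)acetaldehyde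
Product: 12 [6-bromo-3-methyl-2,4-bis(triisopropylsilyloxy)phenyl]methyl (E)-4-(tert-butyldimethylsilyloxy)but-2-enoate
Conditions: LiCl, i-Pr2NEt, MeCN, rt
Reagents that add atoms: none
Why: Horner–Wadsworth–Emmons olefination under mild LiCl/amine conditions should give the E enoate selectively without harming the aryl silyl ethers.

Step 8
Reactants: 12 [6-bromo-3-methyl-2,4-bis(triisopropylsilyloxy)phenyl]methyl (E)-4-(tert-butyldimethylsilyloxy)but-2-enoate
Product: 13 1-bromo-2-({[(3E)-5-(tert-butyldimethylsilyloxy)penta-1,3-dien-2-yl]oxy}methyl)-4-methyl-3,5-bis(triisopropylsilyloxy)benzene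
Conditions: Cp2TiMe2, toluene/THF, 65 °C, dark
Reagents that add atoms: dimethyltitanocene (Cp2TiMe2), [CH3-].[CH3-].[Ti+4].c1cc[cH-]c1.c1cc[cH-]c1
Why: Petasis methylenation turns the ester carbonyl into the enol ether methylene through a titanium methylidene and an oxatitanacyclobutane, the established way from enoates to 2-alkoxy-1,3-dienes, and the neutral conditions keep the acid-labile product intact.

Step 9
Reactants: 13 1-bromo-2-({[(3E)-5-(tert-butyldimethylsilyloxy)penta-1,3-dien-2-yl]oxy}methyl)-4-methyl-3,5-bis(triisopropylsilyloxy)benzene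
Product: 14 3-[(E)-3-(tert-butyldimethylsilyloxy)prop-1-enyl]-7-methyl-6,8-bis(triisopropylsilyloxy)-1H-isochromene
Conditions: Pd2(dba)3 (cat.), [t-Bu3PH]BF4 (cat.), Cy2NMe, 1,4-dioxane, 70 °C
Reagents that add atoms: none
Why: Oxidative addition of zerovalent palladium into the C4a–Br bond is followed by migratory insertion of the tethered 2-alkoxy-1,3-diene with the aryl carbon bonding to the unsubstituted diene terminus C4, so that palladium ends on C3 as an η3-allyl unit spanning C3–C1'–C2', and amine-assisted β-hydride loss from the now benzylic C4 gives the C3=C4–C4a=C8a conjugated 1H-isochromene and returns the catalyst. The closest known reaction type is the intramolecular Mizoroki–Heck cyclisation of aryl halides onto conjugated dienes through π-allylpalladium intermediates, together with 6-endo Heck closures onto heteroatom-substituted alkenes. The pyran ring is closed in the 6-endo-trig mode. No stereocentre is formed, and the E geometry of C1'=C2' should be kept because the syn η3-allyl form is favoured and collapses to the E diene. The step needs 6-endo over 5-exo closure and elimination towards C4 and not towards C3': bonding at C4 gives the allyl-stabilised intermediate whereas bonding at the fully substituted oxygen-bearing C3 would leave a primary alkylpalladium without β-hydrogen, and only loss of a C4 hydrogen puts the new triene in conjugation with the arene. The silyl ethers and the enol ether should be inert to the neutral amine-buffered conditions.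

Step 10
Reactants: 14 3-[(E)-3-(tert-butyldimethylsilyloxy)prop-1-enyl]-7-methyl-6,8-bis(triisopropylsilyloxy)-1H-isochromene
Product: 15 3-[(E)-3-(tert-butyldimethylsilyloxy)prop-1-enyl]-7-methyl-1H-isochromene-6,8-diol
Conditions: Bu4NF (2.2 equiv), THF, –20 °C; then AcOH
Reagents that add atoms: none
Why: Fluoride cleaves aryl silyl ethers much faster than a primary alkyl silyl ether because phenoxide is the better leaving group, so at low temperature only the two phenols should be set free (fluoride desilylation).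

Step 11
Reactants: 15 3-[(E)-3-(tert-butyldimethylsilyloxy)prop-1-enyl]-7-methyl-1H-isochromene-6,8-diol
Product: 16 racemic 3-[(E)-3-(tert-butyldimethylsilyloxy)prop-1-enyl]-7-hydroxy-7-methyl-1H-isochromene-6,8(5H,7H)-dione
Conditions: IBX (1.1 equiv), DMF, 0 °C to rt; then aq. NaHCO3
Reagents that add atoms: 2-iodoxybenzoic acid (IBX), O=C1OI(=O)(O)c2ccccc12
Why: Hydroxylative phenol dearomatisation with the pentavalent iodine reagent proceeds by ligand exchange at a phenolic oxygen and oxygen transfer to the adjacent methyl-bearing C7, which lies ortho to both hydroxyls, and the resulting dione is stabilised as a vinylogous ester through O2–C3=C4–C4a=C8a–C8=O; the new C7 centre is formed racemic on purpose.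

Step 12
Reactants: 16 racemic 3-[(E)-3-(tert-butyldimethylsilyloxy)prop-1-enyl]-7-hydroxy-7-methyl-1H-isochromene-6,8(5H,7H)-dione
Product: 17 racemic 7-hydroxy-3-[(E)-3-hydroxyprop-1-enyl]-7-methyl-1H-isochromene-6,8(5H,7H)-dione
Conditions: Et3N·3HF, THF, rt
Reagents that add atoms: none
Why: Amine-buffered hydrogen fluoride removes the primary silyl ether (fluoride desilylation) without acid or base strong enough to harm the enol ether or the α-ketol.

Step 13
Reactants: 17 racemic 7-hydroxy-3-[(E)-3-hydroxyprop-1-enyl]-7-methyl-1H-isochromene-6,8(5H,7H)-dione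
Product: 18 (7S)-7-hydroxy-3-[(E)-3-hydroxyprop-1-enyl]-7-methyl-1H-isochromene-6,8(5H,7H)-dione, recovered unreduced; 19 (6R,7R)-6,7-dihydroxy-3-[(E)-3-hydroxyprop-1-enyl]-7-methyl-6,7-dihydro-1H-isochromen-8(5H)-one
Conditions: NADPH-dependent ketoreductase (short-chain dehydrogenase/reductase class, picked from a screening panel), NADP+ (cat.), i-PrOH, KH2PO4/K2HPO4 buffer pH 7, DMSO (cosolvent), 30 °C, to about half conversion; chromatographic separation
Reagents that add atoms: none
Why: In this enzymatic kinetic resolution by ketone reduction the selected enzyme should deliver hydride to the isolated C6 carbonyl of the (7R)-enantiomer only, from the face anti to the C7 hydroxyl, which sets C6 as R under enzyme control, while C8 is inert as a doubly vinylogous ester carbonyl and the (7S)-ketone is left for the other half.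

Step 14
Reactants: 18 (7S)-7-hydroxy-3-[(E)-3-hydroxyprop-1-enyl]-7-methyl-1H-isochromene-6,8(5H,7H)-dione
Product: 20 (E)-3-[(7S)-7-hydroxy-7-methyl-6,8-dioxo-5,6,7,8-tetrahydro-1H-isochromen-3-yl]prop-2-enyl acetate
Conditions: Ac2O (1.1 equiv), pyridine, CH2Cl2, 0 °C
Reagents that add atoms: acetic anhydride, CC(=O)OC(C)=O
Why: Acetylation without an acyl-transfer catalyst should acylate the primary allylic alcohol and leave the hindered tertiary α-ketol hydroxyl.

Step 15
Reactants: 19 (6R,7R)-6,7-dihydroxy-3-[(E)-3-hydroxyprop-1-enyl]-7-methyl-6,7-dihydro-1H-isochromen-8(5H)-one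
Product: 21 (E)-3-[(6R,7R)-6,7-dihydroxy-7-methyl-8-oxo-5,6,7,8-tetrahydro-1H-isochromen-3-yl]prop-2-enal
Conditions: MnO2, CH2Cl2, rt
Reagents that add atoms: none
Why: Activated MnO2 oxidises only the allylic primary alcohol to the E enal (allylic oxidation) and leaves the secondary and tertiary hydroxyls.

Step 16
Reactants: 22 orsellinic acid (2,4-dihydroxy-6-methylbenzoic acid)
Product: 23 tert-butyldimethylsilyl 2,4-bis(tert-butyldimethylsilyloxy)-6-methylbenzoate
Conditions: t-BuMe2SiCl, imidazole, DMF, rt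
Reagents that add atoms: tert-butyldimethylsilyl chloride, CC(C)(C)[Si](C)(C)Cl
Why: Exhaustive silylation gives the bis-silyl ether silyl ester in one operation.

Step 17
Reactants: 23 tert-butyldimethylsilyl 2,4-bis(tert-butyldimethylsilyloxy)-6-methylbenzoate
Product: 24 2,4-bis(tert-butyldimethylsilyloxy)-6-methylbenzoyl chloride
Conditions: (COCl)2, DMF (cat.), CH2Cl2, 0 °C to rt
Reagents that add atoms: oxalyl chloride, O=C(Cl)C(Cl)=O
Why: Silyl esters are converted into acid chlorides by oxalyl chloride with catalytic DMF (Vilsmeier-type activation) under neutral conditions, so the aryl silyl ethers should survive.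

Step 18
Reactants: 20 (E)-3-[(7S)-7-hydroxy-7-methyl-6,8-dioxo-5,6,7,8-tetrahydro-1H-isochromen-3-yl]prop-2-enyl acetate; 24 2,4-bis(tert-butyldimethylsilyloxy)-6-methylbenzoyl chloride
Product: 25 (7S)-3-[(E)-3-acetoxyprop-1-enyl]-7-methyl-6,8-dioxo-5,6,7,8-tetrahydro-1H-isochromen-7-yl 2,4-bis(tert-butyldimethylsilyloxy)-6-methylbenzoate
Conditions: 4-dimethylaminopyridine, Et3N, CH2Cl2, 0 °C to rt
Reagents that add atoms: none
Why: Nucleophilic acyl-transfer catalysis should esterify the tertiary C7 hydroxyl, and any acyl group that first lands on the C6 enol oxygen is expected to pass to the neighbouring tertiary oxygen because the enol ester is the higher-energy ester; C7 is quaternary and cannot epimerise.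

Step 19
Reactants: 21 (E)-3-[(6R,7R)-6,7-dihydroxy-7-methyl-8-oxo-5,6,7,8-tetrahydro-1H-isochromen-3-yl]prop-2-enal; 24 2,4-bis(tert-butyldimethylsilyloxy)-6-methylbenzoyl chloride
Product: 26 (6R,7R)-7-hydroxy-7-methyl-8-oxo-3-[(E)-3-oxoprop-1-enyl]-5,6,7,8-tetrahydro-1H-isochromen-6-yl 2,4-bis(tert-butyldimethylsilyloxy)-6-methylbenzoate
Conditions: 4-dimethylaminopyridine (cat.), Et3N, CH2Cl2, –20 to 0 °C
Reagents that add atoms: none
Why: Under catalytic acyl-transfer conditions the secondary C6 hydroxyl is acylated much faster than the tertiary C7 hydroxyl, so the ester goes to C6 with both stereocentres untouched.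

Step 20
Reactants: 25 (7S)-3-[(E)-3-acetoxyprop-1-enyl]-7-methyl-6,8-dioxo-5,6,7,8-tetrahydro-1H-isochromen-7-yl 2,4-bis(tert-butyldimethylsilyloxy)-6-methylbenzoate; 26 (6R,7R)-7-hydroxy-7-methyl-8-oxo-3-[(E)-3-oxoprop-1-enyl]-5,6,7,8-tetrahydro-1H-isochromen-6-yl 2,4-bis(tert-butyldimethylsilyloxy)-6-methylbenzoate
Product: 27 tetrakis(tert-butyldimethylsilyl) ether of the target (all four orsellinate hydroxyls silylated; 7S in the acetate half, 6R,7R in the other half, C5=C1'' Z, C2''=C3'' E)
Conditions: ethylenediammonium diacetate (cat.), 4 Å molecular sieves, CH2Cl2, rt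
Reagents that add atoms: none
Why: In this Knoevenagel condensation the C5 methylene of 25, acidic as part of a vinylogous 1,3-dicarbonyl unit (C6=O and, through C4a=C8a, C8=O), adds to the iminium-activated enal of 26 and water is lost, and the Z geometry at C5=C1'' is expected as the thermodynamic one because it keeps the chain away from the C4 hydrogen.

Step 21
Reactants: 27 tetrakis(tert-butyldimethylsilyl) ether of the target
Product: 28 the target, (7S)-3-[(E)-3-acetoxyprop-1-enyl]-5-{(Z,2E)-3-[(6R,7R)-6-(2,4-dihydroxy-6-methylbenzoyloxy)-7-hydroxy-7-methyl-8-oxo-5,6,7,8-tetrahydro-1H-isochromen-3-yl]prop-2-enylidene}-7-methyl-6,8-dioxo-5,6,7,8-tetrahydro-1H-isochromen-7-yl 2,4-dihydroxy-6-methylbenzoate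
Conditions: Et3N·3HF, THF, 0 °C to rt
Reagents that add atoms: none
Why: Amine-buffered hydrogen fluoride cleaves the four aryl silyl ethers under nearly neutral conditions (fluoride desilylation), which the allylic acetate, the benzoates, the enol ethers and the tetraene should tolerate.

**Compound list**

1 | 2,6-dimethoxytoluene | COc1cccc(OC)c1C | starting material
2 | 2-(3,5-dimethoxy-4-methylphenyl)-4,4,5,5-tetramethyl-1,3,2-dioxaborolane | COc1cc(B2OC(C)(C)C(C)(C)O2)cc(OC)c1C | intermediate (not isolated)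
3 | 5-bromo-1,3-dimethoxy-2-methylbenzene | COc1cc(Br)cc(OC)c1C | intermediate
4 | N-[(6-bromo-2,4-dimethoxy-3-methylphenyl)methylidene]-N-methylmethanaminium chloride | C[N+](C)=Cc1c(Br)cc(OC)c(C)c1OC.[Cl-] | intermediate (not isolated)
5 | 6-bromo-2,4-dimethoxy-3-methylbenzaldehyde | O=Cc1c(Br)cc(OC)c(C)c1OC | intermediate
6 | 6-bromo-2,4-dihydroxy-3-methylbenzaldehyde | O=Cc1c(Br)cc(O)c(C)c1O | intermediate
7 | 6-bromo-3-methyl-2,4-bis(triisopropylsilyloxy)benzaldehyde | O=Cc1c(Br)cc(O[Si](C(C)C)(C(C)C)C(C)C)c(C)c1O[Si](C(C)C)(C(C)C)C(C)C | intermediate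
8 | [6-bromo-3-methyl-2,4-bis(triisopropylsilyloxy)phenyl]methanol | OCc1c(Br)cc(O[Si](C(C)C)(C(C)C)C(C)C)c(C)c1O[Si](C(C)C)(C(C)C)C(C)C | intermediate
9 | (diethoxyphosphoryl)acetic acid | CCOP(=O)(CC(=O)O)OCC | starting material
10 | [6-bromo-3-methyl-2,4-bis(triisopropylsilyloxy)phenyl]methyl (diethoxyphosphoryl)acetate | CCOP(=O)(CC(=O)OCc1c(Br)cc(O[Si](C(C)C)(C(C)C)C(C)C)c(C)c1O[Si](C(C)C)(C(C)C)C(C)C)OCC | intermediate
11 | (tert-butyldimethylsilyloxy)acetaldehyde | CC(C)(C)[Si](C)(C)OCC=O | starting material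
12 | [6-bromo-3-methyl-2,4-bis(triisopropylsilyloxy)phenyl]methyl (E)-4-(tert-butyldimethylsilyloxy)but-2-enoate | O=C(OCc1c(Br)cc(O[Si](C(C)C)(C(C)C)C(C)C)c(C)c1O[Si](C(C)C)(C(C)C)C(C)C)/C=C/CO[Si](C)(C)C(C)(C)C | intermediate
13 | 1-bromo-2-({[(3E)-5-(tert-butyldimethylsilyloxy)penta-1,3-dien-2-yl]oxy}methyl)-4-methyl-3,5-bis(triisopropylsilyloxy)benzene | C=C(OCc1c(Br)cc(O[Si](C(C)C)(C(C)C)C(C)C)c(C)c1O[Si](C(C)C)(C(C)C)C(C)C)/C=C/CO[Si](C)(C)C(C)(C)C | intermediate
14 | 3-[(E)-3-(tert-butyldimethylsilyloxy)prop-1-enyl]-7-methyl-6,8-bis(triisopropylsilyloxy)-1H-isochromene | CC(C)(C)[Si](C)(C)OC/C=C/C1=Cc2cc(O[Si](C(C)C)(C(C)C)C(C)C)c(C)c(O[Si](C(C)C)(C(C)C)C(C)C)c2CO1 | intermediate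
15 | 3-[(E)-3-(tert-butyldimethylsilyloxy)prop-1-enyl]-7-methyl-1H-isochromene-6,8-diol | CC(C)(C)[Si](C)(C)OC/C=C/C1=Cc2cc(O)c(C)c(O)c2CO1 | intermediate
16 | racemic 3-[(E)-3-(tert-butyldimethylsilyloxy)prop-1-enyl]-7-hydroxy-7-methyl-1H-isochromene-6,8(5H,7H)-dione | CC(C)(C)[Si](C)(C)OC/C=C/C1=CC2=C(CO1)C(=O)C(C)(O)C(=O)C2 | intermediate
17 | racemic 7-hydroxy-3-[(E)-3-hydroxyprop-1-enyl]-7-methyl-1H-isochromene-6,8(5H,7H)-dione | OC/C=C/C1=CC2=C(CO1)C(=O)C(C)(O)C(=O)C2 | intermediate
18 | (7S)-7-hydroxy-3-[(E)-3-hydroxyprop-1-enyl]-7-methyl-1H-isochromene-6,8(5H,7H)-dione | OC/C=C/C1=CC2=C(CO1)C(=O)[C@@](C)(O)C(=O)C2 | intermediate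
19 | (6R,7R)-6,7-dihydroxy-3-[(E)-3-hydroxyprop-1-enyl]-7-methyl-6,7-dihydro-1H-isochromen-8(5H)-one | OC/C=C/C1=CC2=C(CO1)C(=O)[C@](C)(O)[C@H](O)C2 | intermediate
20 | (E)-3-[(7S)-7-hydroxy-7-methyl-6,8-dioxo-5,6,7,8-tetrahydro-1H-isochromen-3-yl]prop-2-enyl acetate | CC(=O)OC/C=C/C1=CC2=C(CO1)C(=O)[C@@](C)(O)C(=O)C2 | intermediate
21 | (E)-3-[(6R,7R)-6,7-dihydroxy-7-methyl-8-oxo-5,6,7,8-tetrahydro-1H-isochromen-3-yl]prop-2-enal | O=C/C=C/C1=CC2=C(CO1)C(=O)[C@](C)(O)[C@H](O)C2 | intermediate
22 | orsellinic acid (2,4-dihydroxy-6-methylbenzoic acid) | Cc1cc(O)cc(O)c1C(=O)O | starting material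
23 | tert-butyldimethylsilyl 2,4-bis(tert-butyldimethylsilyloxy)-6-methylbenzoate | Cc1cc(O[Si](C)(C)C(C)(C)C)cc(O[Si](C)(C)C(C)(C)C)c1C(=O)O[Si](C)(C)C(C)(C)C | intermediate
24 | 2,4-bis(tert-butyldimethylsilyloxy)-6-methylbenzoyl chloride | Cc1cc(O[Si](C)(C)C(C)(C)C)cc(O[Si](C)(C)C(C)(C)C)c1C(=O)Cl | intermediate
25 | (7S)-3-[(E)-3-acetoxyprop-1-enyl]-7-methyl-6,8-dioxo-5,6,7,8-tetrahydro-1H-isochromen-7-yl 2,4-bis(tert-butyldimethylsilyloxy)-6-methylbenzoate | CC(=O)OC/C=C/C1=CC2=C(CO1)C(=O)[C@@](C)(OC(=O)c1c(C)cc(O[Si](C)(C)C(C)(C)C)cc1O[Si](C)(C)C(C)(C)C)C(=O)C2 | intermediate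
26 | (6R,7R)-7-hydroxy-7-methyl-8-oxo-3-[(E)-3-oxoprop-1-enyl]-5,6,7,8-tetrahydro-1H-isochromen-6-yl 2,4-bis(tert-butyldimethylsilyloxy)-6-methylbenzoate | O=C/C=C/C1=CC2=C(CO1)C(=O)[C@](C)(O)[C@H](OC(=O)c1c(C)cc(O[Si](C)(C)C(C)(C)C)cc1O[Si](C)(C)C(C)(C)C)C2 | intermediate
27 | tetrakis(tert-butyldimethylsilyl) ether of the target | CC(=O)OC/C=C/C1=CC2=C(CO1)C(=O)[C@@](C)(OC(=O)c1c(C)cc(O[Si](C)(C)C(C)(C)C)cc1O[Si](C)(C)C(C)(C)C)C(=O)/C2=C\C=C\C1=CC2=C(CO1)C(=O)[C@](C)(O)[C@H](OC(=O)c1c(C)cc(O[Si](C)(C)C(C)(C)C)cc1O[Si](C)(C)C(C)(C)C)C2 | intermediate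
28 | target (CNP0283591.2) | CC(=O)OC/C=C/C1=CC2=C(CO1)C(=O)[C@@](C)(OC(=O)c1c(C)cc(O)cc1O)C(=O)/C2=C\C=C\C1=CC2=C(CO1)C(=O)[C@](C)(O)[C@H](OC(=O)c1c(C)cc(O)cc1O)C2 | target

**Totals and risks**

Total step count: 21. Longest linear sequence: 17 steps (steps 1 to 13, then 14, 18, 20, 21; the branch through 15 and 19 is equally long).

Steps most likely to fail:

Step 11. Oxygen may be delivered to the unsubstituted C5 position instead of C7, or the electron-rich dienyl ether may be oxidised. Fallback, from 15 back to 16: acetoxylative dearomatisation (Wessely acetoxylation) with Pb(OAc)4 in CH2Cl2 over solid NaHCO3 at –40 °C, which delivers the acyloxy group from an aryloxy–lead intermediate to an alkyl-bearing ortho carbon, would give the racemic 7-acetoxy-6,8-dione F5; methanolysis of the tertiary acetate (K2CO3, MeOH, 0 °C) would return the route at 16.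

Step 13. The enzyme may not discriminate between the two enantiomers, so that both are reduced or the resolution stalls. Fallback, from 16 back to 18 and 19: Corey–Bakshi–Shibata reduction of racemic 16 with (S)-2-methyl-CBS-oxazaborolidine and catecholborane at –78 °C would reduce C6 of both enantiomers under reagent control (large side the quaternary C7, small side the C5 methylene) to the 6R alcohols, that is the cis diol (6R,7R)-silyl ether F6 and the trans diol (6R,7S)-silyl ether F7, which are diastereomers and separable on silica. Desilylation of F6 with Et3N·3HF would return the route at 19. F7 would be oxidised back at C6 with Dess–Martin periodinane to the (7S)-ketone silyl ether F8, and its desilylation would return the route at 18.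

Step 9. The ring may close in the 5-exo mode at C3, or the dienyl ether may hydrolyse before insertion. Fallback, from 8 back to 14, keeping the same C4–C4a ring closure: acetylation of 8 (Ac2O, pyridine) would give the benzylic acetate F1; palladium-catalysed intramolecular α-arylation of its lithium enolate (Pd2(dba)3, t-Bu3P, LiN(SiMe3)2, toluene, rt) would close the lactone to the isochroman-3-one F2; O-phosphorylation of the lactone enolate (KN(SiMe3)2, (PhO)2P(O)Cl, THF, –78 °C) would give the ketene acetal phosphate F3; Stille coupling (Pd(PPh3)4, LiCl, THF, reflux) with the vinylstannane F4, made by hydrostannylation of tert-butyldimethyl(prop-2-ynyloxy)silane with Bu3SnH, would return the route at 14.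

**Further compounds**

F1 | step 9 | [6-bromo-3-methyl-2,4-bis(triisopropylsilyloxy)phenyl]methyl acetate | CC(=O)OCc1c(Br)cc(O[Si](C(C)C)(C(C)C)C(C)C)c(C)c1O[Si](C(C)C)(C(C)C)C(C)C
F2 | step 9 | 7-methyl-6,8-bis(triisopropylsilyloxy)-1,4-dihydro-3H-isochromen-3-one | O=C1Cc2cc(O[Si](C(C)C)(C(C)C)C(C)C)c(C)c(O[Si](C(C)C)(C(C)C)C(C)C)c2CO1
F3 | step 9 | 7-methyl-6,8-bis(triisopropylsilyloxy)-1H-isochromen-3-yl diphenyl phosphate | O=P(OC1=Cc2cc(O[Si](C(C)C)(C(C)C)C(C)C)c(C)c(O[Si](C(C)C)(C(C)C)C(C)C)c2CO1)(Oc1ccccc1)Oc1ccccc1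
F4 | step 9 | (E)-tert-butyldimethyl{[3-(tributylstannyl)prop-2-enyl]oxy}silane | CCCC[Sn](CCCC)(CCCC)/C=C/CO[Si](C)(C)C(C)(C)C
F5 | step 11 | racemic 3-[(E)-3-(tert-butyldimethylsilyloxy)prop-1-enyl]-7-methyl-6,8-dioxo-5,6,7,8-tetrahydro-1H-isochromen-7-yl acetate | CC(C)(C)[Si](C)(C)OC/C=C/C1=CC2=C(CO1)C(=O)C(C)(OC(C)=O)C(=O)C2
F6 | step 13 | (6R,7R)-3-[(E)-3-(tert-butyldimethylsilyloxy)prop-1-enyl]-6,7-dihydroxy-7-methyl-6,7-dihydro-1H-isochromen-8(5H)-one | CC(C)(C)[Si](C)(C)OC/C=C/C1=CC2=C(CO1)C(=O)[C@](C)(O)[C@H](O)C2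
F7 | step 13 | (6R,7S)-3-[(E)-3-(tert-butyldimethylsilyloxy)prop-1-enyl]-6,7-dihydroxy-7-methyl-6,7-dihydro-1H-isochromen-8(5H)-one | CC(C)(C)[Si](C)(C)OC/C=C/C1=CC2=C(CO1)C(=O)[C@@](C)(O)[C@H](O)C2
F8 | step 13 | (7S)-3-[(E)-3-(tert-butyldimethylsilyloxy)prop-1-enyl]-7-hydroxy-7-methyl-1H-isochromene-6,8(5H,7H)-dione | CC(C)(C)[Si](C)(C)OC/C=C/C1=CC2=C(CO1)C(=O)[C@@](C)(O)C(=O)C2
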